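**Retrosynthetic overview**

1. Core locants: C1 = ring CH carrying the CH2CH2CH2O arm, C2 = enal-bearing ring carbon, C5 = C(OH)CH3, C6 = quaternary carbon. The strategy rests on the five-carbon chain C2–C1–CH2–CH2–CH2(O): joined between the arm terminus and C2 it is a cyclopentanone cis-fused to the cyclohexane ring. A cis-hydrindan-1-one is therefore cut between its carbonyl carbon and the ring-fusion carbon by Baeyer–Villiger oxygen insertion (δ-lactone, then LiAlH4), which delivers the arm and an oxygen on C2 together.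
2. Ring order: the cyclohexane ring is built first, onto the preformed five-membered ring, by an enantioselective Diels–Alder reaction of cyclopent-2-en-1-one with the 2-silyloxy diene from pent-1-en-3-one; the five-membered ring is then enlarged to the lactone and opened.
3. C6 comes from convex-face α′-allylation of the enone made by Saegusa–Ito oxidation, C5 from MeLi addition. The allyl group becomes the side-chain aldehyde (HWE with a geranyl-derived β-ketophosphonate, then CBS reduction for the (R)-carbinol).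
4. Enal: the arm alcohol carries a phosphonopropionate that olefinates the C2 ketone intramolecularly; the eight-membered lactone fixes the later CHO cis to C1, and i-Bu2AlH then MnO2 free the enal and the arm alcohol.
5. Last: esterification with (11Z)-hexadec-11-enoic acid and removal of the two triethylsilyl groups.

Key step: step 12

Remark: the (R)-oxazaborolidinium catalyst of step 2 is assumed to shield the same α-carbon face of cyclopent-2-en-1-one as it does for acrylates (boron on the carbonyl lone pair syn to the vinylic α-H); this gives 4 as drawn, and the (S)-catalyst would be used if the sense were opposite.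
Remark: the carbinol carbon of 5–15 and the phosphonate-bearing carbon of 21 and 22 are temporary stereocentres; 5 is drawn as the convex-face hydride adduct, and 21 and 22 are epimer mixtures at CH(CH3)P.

**Route**

Step 1
Reactants: 1 pent-1-en-3-one
Product: 2 (Z)-triisopropyl(penta-1,3-dien-3-yloxy)silane
Conditions: i-Pr3SiOSO2CF3, Et3N, CH2Cl2, 0 °C
Reagents that add atoms: triisopropylsilyl trifluoromethanesulfonate, CC(C)[Si](C(C)C)(C(C)C)OS(=O)(=O)C(F)(F)F
Why: Silyl enol ether formation by soft enolisation of the ethyl ketone should give the 2-silyloxy diene, the (Z)-enol ether being favoured because it keeps the methyl group away from the vinyl group.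

Step 2
Reactants: 3 cyclopent-2-en-1-one; 2 (Z)-triisopropyl(penta-1,3-dien-3-yloxy)silane
Product: 4 (3aS,4R,7aR)-4-methyl-5-[(triisopropylsilyl)oxy]-2,3,3a,4,7,7a-hexahydro-1H-inden-1-one (cis-fused endo adduct)
Conditions: (R)-1-(2-methylphenyl)-3,3-diphenyltetrahydro-1H,3H-pyrrolo[1,2-c][1,3,2]oxazaborole (20 mol%), HN(SO2CF3)2 (18 mol%), CH2Cl2, −78 to −20 °C
Reagents that add atoms: none
Why: Diels–Alder reaction catalysed by a chiral oxazaborolidinium salt: the enol-ether terminus of the diene bonds to the enone β-carbon, endo addition gives the cis ring fusion, and the catalyst screens one enone face, which sets C3a and C7a (C4 is set by the endo mode and is erased in step 6).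

Step 3
Reactants: 4 the Diels–Alder adduct
Product: 5 (1S,3aR,4R,7aR)-4-methyl-5-[(triisopropylsilyl)oxy]-2,3,3a,4,7,7a-hexahydro-1H-inden-1-ol
Conditions: NaBH4, MeOH/THF, 0 °C
Reagents that add atoms: none
Why: Borohydride carbonyl reduction masks the cyclopentanone; hydride should enter from the convex face of the cis-fused bicycle (temporary carbinol centre), and the hindered silyl enol ether is not touched.

Step 4
Reactants: 5 the hydrindenol
Product: 6 (1S,3aR,4R,7aR)-1-(benzyloxy)-4-methyl-5-[(triisopropylsilyl)oxy]-2,3,3a,4,7,7a-hexahydro-1H-indene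
Conditions: NaH, BnBr, n-Bu4NI (cat.), THF/DMF, 0 °C to rt
Reagents that add atoms: benzyl bromide, BrCc1ccccc1
Why: Williamson etherification of the sodium alkoxide; the triisopropylsilyl enol ether is stable to base.

Step 5
Reactants: 6 the benzyl ether
Product: 7 (1S,3aR,4R,7aR)-1-(benzyloxy)-4-methyl-1,2,3,3a,4,7a-hexahydro-5H-inden-5-one
Conditions: Pd(OAc)2 (1.1 equiv), MeCN, rt
Reagents that add atoms: none
Why: Saegusa–Ito oxidation: the palladium enolate at C6 loses β-hydride from C7, so the enone forms on the side fixed by the cycloaddition and the C4 α′-hydrogen becomes the only enolisable position next to the carbonyl.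

Step 6
Reactants: 7 the enone; 8 allyl bromide
Product: 10 (1S,3aR,4S,7aR)-1-(benzyloxy)-4-methyl-4-(prop-2-en-1-yl)-1,2,3,3a,4,7a-hexahydro-5H-inden-5-one, via lithium dienolate 9 (not isolated)
Conditions: LiN(i-Pr)2, THF, −78 °C; then 8, DMPU, −78 to −30 °C
Reagents that add atoms: none
Why: Kinetic α′-deprotonation gives the cross-conjugated lithium dienolate 9, which can be C-alkylated only at C4 (enolate alkylation); the C3a–C3 bond stands pseudoaxial on the concave face, so allyl bromide should enter on the convex face and set the quaternary carbon as (4S).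

Step 7
Reactants: 10 the allylated enone
Product: 11 (1S,3aR,4S,5S,7aR)-1-(benzyloxy)-4,5-dimethyl-4-(prop-2-en-1-yl)-2,3,3a,4,5,7a-hexahydro-1H-inden-5-ol
Conditions: MeLi, Et2O/THF, −78 °C; then H2O
Reagents that add atoms: methyllithium, [Li]C
Why: 1,2-Addition of the organolithium to the enone carbonyl; the C3a–C3 bond lies over the concave face in a 1,3-relationship to the carbonyl, so methyl should enter from the convex face and give the (5S)-carbinol with methyl cis to the allyl group.

Step 8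
Reactants: 11 the tertiary allylic alcohol
Product: 13 3-[(1S,3aR,4S,5S,7aR)-1-(benzyloxy)-5-hydroxy-4,5-dimethyl-2,3,3a,4,5,7a-hexahydro-1H-inden-4-yl]propan-1-ol, via B-alkyl-9-borabicyclononane 12 (not isolated)
Conditions: 9-BBN (9-borabicyclo[3.3.1]nonane, 2.5 equiv), THF, 0 °C to rt; then aq. NaOH, H2O2, 0 °C
Reagents that add atoms: hydrogen peroxide, OO
Why: Hydroboration–oxidation; 9-BBN selects the monosubstituted alkene over the cis-disubstituted ring alkene and places boron on the terminal carbon.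

Step 9
Reactants: 13 the diol
Product: 14 (1S,3aR,4S,5S,7aR)-1-(benzyloxy)-4,5-dimethyl-5-[(triethylsilyl)oxy]-4-{3-[(triethylsilyl)oxy]propyl}-2,3,3a,4,5,7a-hexahydro-1H-indene
Conditions: Et3SiOSO2CF3 (2.5 equiv), 2,6-lutidine, CH2Cl2, −78 to 0 °C
Reagents that add atoms: triethylsilyl trifluoromethanesulfonate, CC[Si](CC)(CC)OS(=O)(=O)C(F)(F)F
Why: Silyl triflate silylation covers the primary and the tertiary alcohol in one operation; the tertiary silyl ether later keeps that oxygen away from the side-chain aldehyde, with which the free alcohol would form a six-membered lactol.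

Step 10
Reactants: 14 the bis(triethylsilyl) ether
Product: 15 (1S,3aR,4S,5S,7aR)-4,5-dimethyl-5-[(triethylsilyl)oxy]-4-{3-[(triethylsilyl)oxy]propyl}octahydro-1H-inden-1-ol
Conditions: H2 (1 atm), Pd(OH)2 on carbon, EtOAc, rt
Reagents that add atoms: none
Why: Catalytic hydrogenation saturates the ring alkene and hydrogenolyses the benzyl ether in one operation; no stereocentre is formed, and the silyl ethers survive in a non-alcoholic solvent.

Step 11
Reactants: 15 the hydrindanol
Product: 16 (3aR,4S,5S,7aR)-4,5-dimethyl-5-[(triethylsilyl)oxy]-4-{3-[(triethylsilyl)oxy]propyl}octahydro-1H-inden-1-one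
Conditions: Dess–Martin periodinane, NaHCO3, CH2Cl2, rt
Reagents that add atoms: none
Why: Dess–Martin oxidation of the only free alcohol returns the cyclopentanone; epimerisation at C7a would be harmless because that carbon becomes a ketone in step 15.

Step 12
Reactants: 16 the cis-hydrindan-1-one
Product: 18 (4aS,5S,6S,8aR)-5,6-dimethyl-6-[(triethylsilyl)oxy]-5-{3-[(triethylsilyl)oxy]propyl}octahydro-2H-chromen-2-one, via Criegee adduct 17 (not isolated)
Conditions: m-CPBA, NaHCO3, CH2Cl2, 0 °C to rt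
Reagents that add atoms: 3-chloroperoxybenzoic acid, OOC(=O)c1cccc(Cl)c1
Why: Baeyer–Villiger oxidation: the peracid adds to the cyclopentanone carbonyl to give the Criegee adduct 17, in which the C1–C7a bond, anti-periplanar to the O–O bond, migrates to oxygen as 3-chlorobenzoate leaves. The closest known reaction type is the peracid ring expansion of fused bicyclic cyclopentanones to δ-lactones with migration of the ring-fusion carbon. The lactone ring is not closed by a cyclisation: the five-membered ketone ring is enlarged to the six-membered lactone by insertion of oxygen, which cuts the C1–C7a carbon–carbon bond. No stereocentre is created; the migrating carbon keeps its configuration because the shift is concerted and suprafacial, so C8a of 18 is (R) and its hydrogen stays cis to H-4a. The step needs migration of the secondary ring-fusion carbon and not of the C2 methylene, which the higher migratory aptitude of the more substituted carbon secures, and it needs a substrate without alkenes, which is why the allyl group was hydroborated and the ring alkene hydrogenated beforehand. The NaHCO3 buffer keeps 3-chlorobenzoic acid away from the two silyl ethers.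

Step 13
Reactants: 18 the δ-lactone
Product: 19 (1R,2S,3S,4S)-2-(3-hydroxypropyl)-3,4-dimethyl-4-[(triethylsilyl)oxy]-3-{3-[(triethylsilyl)oxy]propyl}cyclohexan-1-ol
Conditions: LiAlH4, THF, 0 °C; then aq. potassium sodium tartrate
Reagents that add atoms: none
Why: Hydride reduction of the lactone to the diol frees the three-carbon arm as a primary alcohol and leaves the oxygen on C2; silyl ethers are stable to LiAlH4.

Step 14
Reactants: 19 the diol; 20 2-(diethoxyphosphoryl)propanoic acid
Product: 21 3-[(1S,2S,3S,6R)-6-hydroxy-2,3-dimethyl-3-[(triethylsilyl)oxy]-2-{3-[(triethylsilyl)oxy]propyl}cyclohexyl]propyl 2-(diethoxyphosphoryl)propanoate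
Conditions: N,N'-diisopropylcarbodiimide, DMAP (cat.), CH2Cl2, 0 °C
Reagents that add atoms: none
Why: Steglich esterification; the primary arm alcohol should react ahead of the ring secondary alcohol, which is flanked by the substituted C1.

Step 15
Reactants: 21 the hydroxy phosphonate
Product: 22 3-[(1S,2S,3S)-2,3-dimethyl-6-oxo-3-[(triethylsilyl)oxy]-2-{3-[(triethylsilyl)oxy]propyl}cyclohexyl]propyl 2-(diethoxyphosphoryl)propanoate
Conditions: Dess–Martin periodinane, NaHCO3, CH2Cl2, rt
Reagents that add atoms: none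
Why: Dess–Martin oxidation of the ring alcohol gives the C2 ketone under near-neutral conditions that should not epimerise the adjacent C1.

Step 16
Reactants: 22 the keto phosphonate
Product: 23 (6aR,7S,8S)-1,7,8-trimethyl-8-[(triethylsilyl)oxy]-7-{3-[(triethylsilyl)oxy]propyl}-4,5,6,6a,7,8,9,10-octahydro-2H-3-benzoxocin-2-one (eight-membered lactone, ring double bond C1=C10a)
Conditions: LiCl, DBU, MeCN, 1 mM (slow addition of 22), rt to 50 °C
Reagents that add atoms: none
Why: Proposed new method: intramolecular Horner–Wadsworth–Emmons olefination of a ketone that closes an eight-membered lactone and forms a tetrasubstituted alkene. The lithium-chelated phosphonate anion (formed by DBU far more readily than the ketone enolate, so C1 should not epimerise) adds reversibly to the neighbouring ketone, and irreversible loss of diethyl phosphate from the oxaphosphetane drives the closure, the 1,2-placement of arm and ketone on the ring holding the two ends close. The eight-membered ring can hold only a cis double bond, which places the ester carbon (the later CHO) cis to C1. The closest known reaction type is the intramolecular HWE closure of keto phosphonoacetates to five- to seven-membered unsaturated lactones and of aldehydes to macrolactones.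

Step 17
Reactants: 23 the eight-membered lactone
Product: 24 (6aR,7S,8S)-7-(3-hydroxypropyl)-1,7,8-trimethyl-8-[(triethylsilyl)oxy]-4,5,6,6a,7,8,9,10-octahydro-2H-3-benzoxocin-2-one
Conditions: pyridinium p-toluenesulfonate (cat.), MeOH/CH2Cl2, 0 °C
Reagents that add atoms: none
Why: Acid-catalysed methanolysis of a silyl ether; the primary triethylsilyl ether should be cleaved much faster than the tertiary one next to the quaternary carbon.

Step 18
Reactants: 24 the primary alcohol
Product: 25 3-[(6aR,7S,8S)-1,7,8-trimethyl-2-oxo-8-[(triethylsilyl)oxy]-4,5,6,6a,7,8,9,10-octahydro-2H-3-benzoxocin-7-yl]propanal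
Conditions: Dess–Martin periodinane, NaHCO3, CH2Cl2, rt
Reagents that add atoms: none
Why: Dess–Martin oxidation to the aldehyde; with the tertiary oxygen silylated no lactol can form and over-oxidation is avoided.

Step 19
Reactants: 26 geranyl chloride
Product: 28 (3E)-4,8-dimethylnona-3,7-dienoic acid, via geranylbarium chloride 27 (not isolated)
Conditions: Ba (activated, made from BaI2 and 2 Li biphenylide, LiC12H10), THF, −78 °C; then CO2, −78 °C; aq. HCl
Reagents that add atoms: carbon dioxide, O=C=O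
Why: Oxidative addition of activated barium gives the allylbarium reagent without loss of alkene geometry at low temperature, and carboxylation of allylbarium reagents takes place at the α-carbon, giving the (E)-β,γ-unsaturated acid.

Step 20
Reactants: 28 (3E)-4,8-dimethylnona-3,7-dienoic acid; 20 2-(diethoxyphosphoryl)propanoic acid
Product: 31 diethyl [(5E)-6,10-dimethyl-3-oxoundeca-5,9-dien-2-yl]phosphonate, via acyl imidazolide 29 (not isolated), via acylated phosphono acid 30 (not isolated)
Conditions: 28, 1,1'-carbonyldiimidazole, THF, rt; then 20, MgCl2, Et3N, MeCN, rt to 40 °C; aq. HCl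
Reagents that add atoms: none
Why: Magnesium-mediated decarboxylative Claisen acylation: the magnesium enolate of the phosphono acid is C-acylated by the imidazolide under weakly basic conditions that should not move the β,γ-double bond, and the β-keto acid 30 loses CO2 on acidification.

Step 21
Reactants: 25 the aldehyde; 31 the β-ketophosphonate
Product: 32 (6aR,7S,8S)-1,7,8-trimethyl-8-[(triethylsilyl)oxy]-7-[(3E,7E)-4,8,12-trimethyl-5-oxotrideca-3,7,11-trien-1-yl]-4,5,6,6a,7,8,9,10-octahydro-2H-3-benzoxocin-2-one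
Conditions: LiCl, i-Pr2NEt, MeCN, rt
Reagents that add atoms: none
Why: Horner–Wadsworth–Emmons olefination under LiCl/amine conditions; the α-methyl β-ketophosphonate should give the (E)-trisubstituted enone, and the weak base should neither conjugate the skipped enone nor open the lactone.

Step 22
Reactants: 32 the enone
Product: 33 (6aR,7S,8S)-7-[(3E,5R,7E)-5-hydroxy-4,8,12-trimethyltrideca-3,7,11-trien-1-yl]-1,7,8-trimethyl-8-[(triethylsilyl)oxy]-4,5,6,6a,7,8,9,10-octahydro-2H-3-benzoxocin-2-one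
Conditions: (S)-1-methyl-3,3-diphenyltetrahydro-1H,3H-pyrrolo[1,2-c][1,3,2]oxazaborole (0.5 equiv), catecholborane, toluene, −78 °C; then MeOH, aq. NaHCO3
Reagents that add atoms: none
Why: Corey–Bakshi–Shibata reduction: the α-methylalkenyl group acts as the large substituent and the CH2 group as the small one, so the (S)-catalyst should give the (R)-allylic alcohol, and catecholborane at −78 °C spares the lactone and the alkenes.

Step 23
Reactants: 33 the allylic alcohol
Product: 34 (6aR,7S,8S)-1,7,8-trimethyl-8-[(triethylsilyl)oxy]-7-{(3E,5R,7E)-4,8,12-trimethyl-5-[(triethylsilyl)oxy]trideca-3,7,11-trien-1-yl}-4,5,6,6a,7,8,9,10-octahydro-2H-3-benzoxocin-2-one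
Conditions: Et3SiCl, imidazole, DMF, 0 °C
Reagents that add atoms: chlorotriethylsilane, CC[Si](CC)(CC)Cl
Why: Silylation of the secondary allylic alcohol, which would otherwise be oxidised by MnO2 in step 25.

Step 24
Reactants: 34 the silylated lactone
Product: 35 (2Z)-2-[(2R,3S,4S)-2-(3-hydroxypropyl)-3,4-dimethyl-4-[(triethylsilyl)oxy]-3-{(3E,5R,7E)-4,8,12-trimethyl-5-[(triethylsilyl)oxy]trideca-3,7,11-trien-1-yl}cyclohexylidene]propan-1-ol
Conditions: i-Bu2AlH (5 equiv), CH2Cl2, −78 to 0 °C; then aq. potassium sodium tartrate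
Reagents that add atoms: none
Why: 1,2-Reduction of the unsaturated lactone by the aluminium hydride opens the template to the allylic alcohol and the arm alcohol with the alkene geometry kept.

Step 25
Reactants: 35 the diol
Product: 36 (2Z)-2-[(2R,3S,4S)-2-(3-hydroxypropyl)-3,4-dimethyl-4-[(triethylsilyl)oxy]-3-{(3E,5R,7E)-4,8,12-trimethyl-5-[(triethylsilyl)oxy]trideca-3,7,11-trien-1-yl}cyclohexylidene]propanal
Conditions: MnO2 (activated, excess), CH2Cl2, rt
Reagents that add atoms: none
Why: Manganese dioxide oxidation is selective for the allylic primary alcohol, so the saturated arm alcohol stays free and the enal geometry is kept.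

Step 26
Reactants: 36 the hydroxy enal; 37 (11Z)-hexadec-11-enoic acid
Product: 38 the 3-O,5′-O-bis(triethylsilyl) ether of the target: 3-[(1R,2S,3S,6Z)-2,3-dimethyl-6-(1-oxopropan-2-ylidene)-3-[(triethylsilyl)oxy]-2-{(3E,5R,7E)-4,8,12-trimethyl-5-[(triethylsilyl)oxy]trideca-3,7,11-trien-1-yl}cyclohexyl]propyl (11Z)-hexadec-11-enoate
Conditions: N,N'-diisopropylcarbodiimide, DMAP (cat.), CH2Cl2, 0 °C to rt
Reagents that add atoms: none
Why: Steglich esterification of the only free hydroxyl group with the fatty acid; the enal and the silyl ethers are inert.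

Step 27
Reactants: 38 the bis(triethylsilyl) ether
Product: 39 CNP0177216.2, 3-[(1R,2S,3S,6Z)-3-hydroxy-2-[(3E,5R,7E)-5-hydroxy-4,8,12-trimethyltrideca-3,7,11-trien-1-yl]-2,3-dimethyl-6-(1-oxopropan-2-ylidene)cyclohexyl]propyl (11Z)-hexadec-11-enoate
Conditions: HF·pyridine, pyridine, THF, 0 °C to rt
Reagents that add atoms: none
Why: Fluoride cleavage of both triethylsilyl ethers under pyridine-buffered conditions that should leave the ester, the enal and the allylic alcohol untouched.

**Compound list**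

1 | pent-1-en-3-one | CCC(=O)C=C | starting material
2 | (Z)-triisopropyl(penta-1,3-dien-3-yloxy)silane | C/C=C(\O[Si](C(C)C)(C(C)C)C(C)C)C=C | intermediate
3 | cyclopent-2-en-1-one | O=C1C=CCC1 | starting material
4 | (3aS,4R,7aR)-4-methyl-5-[(triisopropylsilyl)oxy]-2,3,3a,4,7,7a-hexahydro-1H-inden-1-one | O=C1CC[C@@H]2[C@H]1CC=C(O[Si](C(C)C)(C(C)C)C(C)C)[C@@H]2C | intermediate
5 | (1S,3aR,4R,7aR)-4-methyl-5-[(triisopropylsilyl)oxy]-2,3,3a,4,7,7a-hexahydro-1H-inden-1-ol | O[C@H]1CC[C@@H]2[C@H]1CC=C(O[Si](C(C)C)(C(C)C)C(C)C)[C@@H]2C | intermediate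
6 | (1S,3aR,4R,7aR)-1-(benzyloxy)-4-methyl-5-[(triisopropylsilyl)oxy]-2,3,3a,4,7,7a-hexahydro-1H-indene | O(Cc1ccccc1)[C@H]2CC[C@@H]3[C@H]2CC=C(O[Si](C(C)C)(C(C)C)C(C)C)[C@@H]3C | intermediate
7 | (1S,3aR,4R,7aR)-1-(benzyloxy)-4-methyl-1,2,3,3a,4,7a-hexahydro-5H-inden-5-one | O(Cc1ccccc1)[C@H]2CC[C@@H]3[C@H]2C=CC(=O)[C@@H]3C | intermediate
8 | allyl bromide (3-bromoprop-1-ene) | C=CCBr | starting material
9 | lithium (1S,3aR,7aR)-1-(benzyloxy)-4-methyl-2,3,3a,7a-tetrahydro-1H-inden-5-olate | O(Cc1ccccc1)[C@H]2CC[C@@H]3[C@H]2C=CC(O[Li])=C3C | intermediate (not isolated)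
10 | (1S,3aR,4S,7aR)-1-(benzyloxy)-4-methyl-4-(prop-2-en-1-yl)-1,2,3,3a,4,7a-hexahydro-5H-inden-5-one | O(Cc1ccccc1)[C@H]2CC[C@@H]3[C@H]2C=CC(=O)[C@@]3(C)CC=C | intermediate
11 | (1S,3aR,4S,5S,7aR)-1-(benzyloxy)-4,5-dimethyl-4-(prop-2-en-1-yl)-2,3,3a,4,5,7a-hexahydro-1H-inden-5-ol | O(Cc1ccccc1)[C@H]2CC[C@@H]3[C@H]2C=C[C@](C)(O)[C@@]3(C)CC=C | intermediate
12 | 9-{3-[(1S,3aR,4S,5S,7aR)-1-(benzyloxy)-5-hydroxy-4,5-dimethyl-2,3,3a,4,5,7a-hexahydro-1H-inden-4-yl]propyl}-9-borabicyclo[3.3.1]nonane | O(Cc1ccccc1)[C@H]2CC[C@@H]3[C@H]2C=C[C@](C)(O)[C@@]3(C)CCCB4C5CCCC4CCC5 | intermediate (not isolated)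
13 | 3-[(1S,3aR,4S,5S,7aR)-1-(benzyloxy)-5-hydroxy-4,5-dimethyl-2,3,3a,4,5,7a-hexahydro-1H-inden-4-yl]propan-1-ol | O(Cc1ccccc1)[C@H]2CC[C@@H]3[C@H]2C=C[C@](C)(O)[C@@]3(C)CCCO | intermediate
14 | (1S,3aR,4S,5S,7aR)-1-(benzyloxy)-4,5-dimethyl-5-[(triethylsilyl)oxy]-4-{3-[(triethylsilyl)oxy]propyl}-2,3,3a,4,5,7a-hexahydro-1H-indene | O(Cc1ccccc1)[C@H]2CC[C@@H]3[C@H]2C=C[C@](C)(O[Si](CC)(CC)CC)[C@@]3(C)CCCO[Si](CC)(CC)CC | intermediate
15 | (1S,3aR,4S,5S,7aR)-4,5-dimethyl-5-[(triethylsilyl)oxy]-4-{3-[(triethylsilyl)oxy]propyl}octahydro-1H-inden-1-ol | O[C@H]1CC[C@@H]2[C@H]1CC[C@](C)(O[Si](CC)(CC)CC)[C@@]2(C)CCCO[Si](CC)(CC)CC | intermediate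
16 | (3aR,4S,5S,7aR)-4,5-dimethyl-5-[(triethylsilyl)oxy]-4-{3-[(triethylsilyl)oxy]propyl}octahydro-1H-inden-1-one | O=C1CC[C@@H]2[C@H]1CC[C@](C)(O[Si](CC)(CC)CC)[C@@]2(C)CCCO[Si](CC)(CC)CC | intermediate
17 | Criegee adduct of 16: 1-hydroxy-1-[(3-chlorobenzoyl)peroxy] derivative | OC1(OOC(=O)c2cccc(Cl)c2)CC[C@@H]3[C@H]1CC[C@](C)(O[Si](CC)(CC)CC)[C@@]3(C)CCCO[Si](CC)(CC)CC | intermediate (not isolated)
18 | (4aS,5S,6S,8aR)-5,6-dimethyl-6-[(triethylsilyl)oxy]-5-{3-[(triethylsilyl)oxy]propyl}octahydro-2H-chromen-2-one | O=C1CC[C@@H]2[C@H](O1)CC[C@](C)(O[Si](CC)(CC)CC)[C@@]2(C)CCCO[Si](CC)(CC)CC | intermediate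
19 | (1R,2S,3S,4S)-2-(3-hydroxypropyl)-3,4-dimethyl-4-[(triethylsilyl)oxy]-3-{3-[(triethylsilyl)oxy]propyl}cyclohexan-1-ol | OCCC[C@@H]1[C@H](O)CC[C@](C)(O[Si](CC)(CC)CC)[C@@]1(C)CCCO[Si](CC)(CC)CC | intermediate
20 | 2-(diethoxyphosphoryl)propanoic acid | CCOP(=O)(OCC)C(C)C(=O)O | starting material
21 | 3-[(1S,2S,3S,6R)-6-hydroxy-2,3-dimethyl-3-[(triethylsilyl)oxy]-2-{3-[(triethylsilyl)oxy]propyl}cyclohexyl]propyl 2-(diethoxyphosphoryl)propanoate | CCOP(=O)(OCC)C(C)C(=O)OCCC[C@@H]1[C@H](O)CC[C@](C)(O[Si](CC)(CC)CC)[C@@]1(C)CCCO[Si](CC)(CC)CC | intermediate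
22 | 3-[(1S,2S,3S)-2,3-dimethyl-6-oxo-3-[(triethylsilyl)oxy]-2-{3-[(triethylsilyl)oxy]propyl}cyclohexyl]propyl 2-(diethoxyphosphoryl)propanoate | CCOP(=O)(OCC)C(C)C(=O)OCCC[C@@H]1C(=O)CC[C@](C)(O[Si](CC)(CC)CC)[C@@]1(C)CCCO[Si](CC)(CC)CC | intermediate
23 | (6aR,7S,8S)-1,7,8-trimethyl-8-[(triethylsilyl)oxy]-7-{3-[(triethylsilyl)oxy]propyl}-4,5,6,6a,7,8,9,10-octahydro-2H-3-benzoxocin-2-one | O=C1OCCC[C@@H]2/C(=C1/C)CC[C@](C)(O[Si](CC)(CC)CC)[C@@]2(C)CCCO[Si](CC)(CC)CC | intermediate
24 | (6aR,7S,8S)-7-(3-hydroxypropyl)-1,7,8-trimethyl-8-[(triethylsilyl)oxy]-4,5,6,6a,7,8,9,10-octahydro-2H-3-benzoxocin-2-one | O=C1OCCC[C@@H]2/C(=C1/C)CC[C@](C)(O[Si](CC)(CC)CC)[C@@]2(C)CCCO | intermediate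
25 | 3-[(6aR,7S,8S)-1,7,8-trimethyl-2-oxo-8-[(triethylsilyl)oxy]-4,5,6,6a,7,8,9,10-octahydro-2H-3-benzoxocin-7-yl]propanal | O=C1OCCC[C@@H]2/C(=C1/C)CC[C@](C)(O[Si](CC)(CC)CC)[C@@]2(C)CCC=O | intermediate
26 | geranyl chloride, (2E)-1-chloro-3,7-dimethylocta-2,6-diene | ClC/C=C(\C)CCC=C(C)C | starting material
27 | [(2E)-3,7-dimethylocta-2,6-dien-1-yl]barium chloride | Cl[Ba]C/C=C(\C)CCC=C(C)C | intermediate (not isolated)
28 | (3E)-4,8-dimethylnona-3,7-dienoic acid | OC(=O)C/C=C(\C)CCC=C(C)C | intermediate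
29 | 1-[(3E)-4,8-dimethylnona-3,7-dienoyl]-1H-imidazole | O=C(C/C=C(\C)CCC=C(C)C)n1ccnc1 | intermediate (not isolated)
30 | (5E)-2-(diethoxyphosphoryl)-2,6,10-trimethyl-3-oxoundeca-5,9-dienoic acid | CCOP(=O)(OCC)C(C)(C(=O)O)C(=O)C/C=C(\C)CCC=C(C)C | intermediate (not isolated)
31 | diethyl [(5E)-6,10-dimethyl-3-oxoundeca-5,9-dien-2-yl]phosphonate | CCOP(=O)(OCC)C(C)C(=O)C/C=C(\C)CCC=C(C)C | intermediate
32 | (6aR,7S,8S)-1,7,8-trimethyl-8-[(triethylsilyl)oxy]-7-[(3E,7E)-4,8,12-trimethyl-5-oxotrideca-3,7,11-trien-1-yl]-4,5,6,6a,7,8,9,10-octahydro-2H-3-benzoxocin-2-one | O=C1OCCC[C@@H]2/C(=C1/C)CC[C@](C)(O[Si](CC)(CC)CC)[C@@]2(C)CC/C=C(\C)C(=O)C/C=C(\C)CCC=C(C)C | intermediate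
33 | (6aR,7S,8S)-7-[(3E,5R,7E)-5-hydroxy-4,8,12-trimethyltrideca-3,7,11-trien-1-yl]-1,7,8-trimethyl-8-[(triethylsilyl)oxy]-4,5,6,6a,7,8,9,10-octahydro-2H-3-benzoxocin-2-one | O=C1OCCC[C@@H]2/C(=C1/C)CC[C@](C)(O[Si](CC)(CC)CC)[C@@]2(C)CC/C=C(\C)[C@H](O)C/C=C(\C)CCC=C(C)C | intermediate
34 | (6aR,7S,8S)-1,7,8-trimethyl-8-[(triethylsilyl)oxy]-7-{(3E,5R,7E)-4,8,12-trimethyl-5-[(triethylsilyl)oxy]trideca-3,7,11-trien-1-yl}-4,5,6,6a,7,8,9,10-octahydro-2H-3-benzoxocin-2-one | O=C1OCCC[C@@H]2/C(=C1/C)CC[C@](C)(O[Si](CC)(CC)CC)[C@@]2(C)CC/C=C(\C)[C@H](O[Si](CC)(CC)CC)C/C=C(\C)CCC=C(C)C | intermediate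
35 | (2Z)-2-[(2R,3S,4S)-2-(3-hydroxypropyl)-3,4-dimethyl-4-[(triethylsilyl)oxy]-3-{(3E,5R,7E)-4,8,12-trimethyl-5-[(triethylsilyl)oxy]trideca-3,7,11-trien-1-yl}cyclohexylidene]propan-1-ol | OCCC[C@@H]1/C(=C(/C)CO)CC[C@](C)(O[Si](CC)(CC)CC)[C@@]1(C)CC/C=C(\C)[C@H](O[Si](CC)(CC)CC)C/C=C(\C)CCC=C(C)C | intermediate
36 | (2Z)-2-[(2R,3S,4S)-2-(3-hydroxypropyl)-3,4-dimethyl-4-[(triethylsilyl)oxy]-3-{(3E,5R,7E)-4,8,12-trimethyl-5-[(triethylsilyl)oxy]trideca-3,7,11-trien-1-yl}cyclohexylidene]propanal | OCCC[C@@H]1/C(=C(/C)C=O)CC[C@](C)(O[Si](CC)(CC)CC)[C@@]1(C)CC/C=C(\C)[C@H](O[Si](CC)(CC)CC)C/C=C(\C)CCC=C(C)C | intermediate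
37 | (11Z)-hexadec-11-enoic acid | CCCC/C=C\CCCCCCCCCC(=O)O | starting material
38 | 3-[(1R,2S,3S,6Z)-2,3-dimethyl-6-(1-oxopropan-2-ylidene)-3-[(triethylsilyl)oxy]-2-{(3E,5R,7E)-4,8,12-trimethyl-5-[(triethylsilyl)oxy]trideca-3,7,11-trien-1-yl}cyclohexyl]propyl (11Z)-hexadec-11-enoate | CCCC/C=C\CCCCCCCCCC(=O)OCCC[C@@H]1/C(=C(/C)C=O)CC[C@](C)(O[Si](CC)(CC)CC)[C@@]1(C)CC/C=C(\C)[C@H](O[Si](CC)(CC)CC)C/C=C(\C)CCC=C(C)C | intermediate
39 | CNP0177216.2, 3-[(1R,2S,3S,6Z)-3-hydroxy-2-[(3E,5R,7E)-5-hydroxy-4,8,12-trimethyltrideca-3,7,11-trien-1-yl]-2,3-dimethyl-6-(1-oxopropan-2-ylidene)cyclohexyl]propyl (11Z)-hexadec-11-enoate | CCCC/C=C\CCCCCCCCCC(=O)OCCC[C@@H]1/C(=C(/C)C=O)CC[C@](C)(O)[C@@]1(C)CC/C=C(\C)[C@H](O)C/C=C(\C)CCC=C(C)C | target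

**Step count**

Total step count: 27 steps.
Longest linear sequence: 25 steps (steps 1–18 and 21–27, from pent-1-en-3-one; 24 from cyclopent-2-en-1-one). Steps 19 and 20 form the side branch to phosphonate 31.

**Steps most likely to fail**

1. Step 16 (Proposed new method). The phosphonate anion may not reach the ketone across the forming eight-membered ring, so that intermolecular olefination to a sixteen-membered dimer, or slow enolisation of the ketone with epimerisation at C1, takes over. The fallback uses known chemistry and forms the C–C bond and the alkene in separate operations. It sets out from 19: the primary alcohol is esterified with 2-bromopropanoic acid (N,N'-diisopropylcarbodiimide, DMAP) to give the bromo ester F1, and Dess–Martin oxidation of the ring alcohol gives the bromo keto ester F2. An intramolecular Reformatsky reaction with SmI2 (THF, high dilution, −78 to 0 °C), a closure known for eight- to fourteen-membered lactones because the samarium enolate is chelated to the carbonyl group, is followed by trapping of the samarium aldolate with Ac2O to give the acetoxy lactone F3. E1cB elimination of acetic acid with DBU in toluene can give only the conjugated alkene, which the ring forces to be cis, and the sequence comes back to the route at 23.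

2. Step 2. Cyclopent-2-en-1-one is a sluggish dienophile, so the catalysed cycloaddition may be slow, may lose enantioselectivity to the uncatalysed pathway, or may proceed with the opposite facial sense. The fallback replaces asymmetric catalysis by a racemic cycloaddition and an enzymatic resolution. It sets out from 2 and 3: Me2AlCl (CH2Cl2, −78 °C) should give 4 together with its enantiomer, the ent-adduct F4, and NaBH4 reduction gives 5 together with the enantiomeric alcohol F5. Lipase-catalysed transesterification (Burkholderia cepacia lipase, vinyl acetate, t-BuOMe) should, by the usual empirical rule for secondary alcohols, acetylate the (1R)-alcohol to the acetate F6 and leave 5, which is separated by chromatography. The sequence comes back to the route at 5.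

3. Step 7. Methyl delivery may occur from the concave face, or with a poor facial ratio, because the convex face also carries the allyl group on the neighbouring quaternary carbon.

**Further compounds**

F1 | step 16 | 3-[(1S,2S,3S,6R)-6-hydroxy-2,3-dimethyl-3-[(triethylsilyl)oxy]-2-{3-[(triethylsilyl)oxy]propyl}cyclohexyl]propyl 2-bromopropanoate | CC(Br)C(=O)OCCC[C@@H]1[C@H](O)CC[C@](C)(O[Si](CC)(CC)CC)[C@@]1(C)CCCO[Si](CC)(CC)CC
F2 | step 16 | 3-[(1S,2S,3S)-2,3-dimethyl-6-oxo-3-[(triethylsilyl)oxy]-2-{3-[(triethylsilyl)oxy]propyl}cyclohexyl]propyl 2-bromopropanoate | CC(Br)C(=O)OCCC[C@@H]1C(=O)CC[C@](C)(O[Si](CC)(CC)CC)[C@@]1(C)CCCO[Si](CC)(CC)CC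
F3 | step 16 | (6aS,7S,8S)-1,7,8-trimethyl-2-oxo-8-[(triethylsilyl)oxy]-7-{3-[(triethylsilyl)oxy]propyl}dodecahydro-10aH-3-benzoxocin-10a-yl acetate (C1 and C10a unassigned) | CC1C(=O)OCCC[C@@H]2C1(OC(C)=O)CC[C@](C)(O[Si](CC)(CC)CC)[C@@]2(C)CCCO[Si](CC)(CC)CC
F4 | step 2 | (3aR,4S,7aS)-4-methyl-5-[(triisopropylsilyl)oxy]-2,3,3a,4,7,7a-hexahydro-1H-inden-1-one | O=C1CC[C@H]2[C@@H]1CC=C(O[Si](C(C)C)(C(C)C)C(C)C)[C@H]2C
F5 | step 2 | (1R,3aS,4S,7aS)-4-methyl-5-[(triisopropylsilyl)oxy]-2,3,3a,4,7,7a-hexahydro-1H-inden-1-ol | O[C@@H]1CC[C@H]2[C@@H]1CC=C(O[Si](C(C)C)(C(C)C)C(C)C)[C@H]2C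
F6 | step 2 | (1R,3aS,4S,7aS)-4-methyl-5-[(triisopropylsilyl)oxy]-2,3,3a,4,7,7a-hexahydro-1H-inden-1-yl acetate | CC(=O)O[C@@H]1CC[C@H]2[C@@H]1CC=C(O[Si](C(C)C)(C(C)C)C(C)C)[C@H]2C
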